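If the rate had simply followed the charge, charging the free catalyst twice over would have given a factor of 2 at 30 % conversion, and 20 mM a factor of 5.13; that is my own plain arithmetic, and you will want more than that from me. I took those as a floor and went to the runs, though no run changes the catalyst charge, so part of what follows is a guess.

| setting | south-east | north | flask |
|---|---|---|---|
| substrate | 0.039 M | 0.078 M | 0.039 M |
| partner | 0.039 M | 0.039 M | 0.0390 M |
| free catalyst | 3.9 mM | 3.9 mM | 3.9 mM |
| added ligand | 7.4 mM | 7.4 mM | 7.4 mM |
| remark | the very flask that is asked about, followed so far | run made earlier |  |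

south-east run (percent of the substrate charged)

| time / min | product / % | substrate / % |
|---|---|---|
| 10.0 | 0 | 100.0 |
| 20.0 | 0.4 | 98.0 |
| 30.0 | 0 | 97.2 |
| 40.0 | 1.0 | 96.4 |
| 50.0 | 1.6 | 95.3 |
| 60.0 | 2.2 | 94.5 |

north run (percent of the substrate charged)

| time / h | product / % | substrate / % |
|---|---|---|
| 0.667 | 0.7 | 97.5 |
| 1.33 | 1.2 | 95.8 |
| 2.00 | 3.2 | 93.7 |
| 2.50 | 4.1 | 92.5 |
| 3.00 | 5.3 | 91.6 |
| 4.00 | 7.6 | 91.2 |

(each reading ± 0.5 percentage points)

- factor on the rate of making product when 30 % of the substrate are converted if free catalyst is charged twice over
- factor on the rate when 30 % of the substrate are converted if free catalyst is charged at 20 mM instead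

- no earlier run changes the charge of free catalyst; that part of a forecast is a guess

In the south-east run, substrate had fallen further than product had risen, and I read that gap as substrate sitting on catalyst. I defined the working share w as the substrate missing but not yet found as product, divided by the catalyst charged, and the reading at 60.0 min gave 33.0 %, with the scatter of two readings in it. I then supposed that the other 2.61 mM was a fixed debt to the added ligand, charged at 7.4 mM, and that all extra catalyst went to work. That set ceilings of 4.03 and 13.5. As the true debt was a guess, I committed to the geometric middle of floor and ceiling, 2.84 and 8.32.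

The forecast gave 2.8 and 11.5, close to mine on the first and above mine on the second, holding that “Extra catalyst titrates the ligand”.

The simulation gave 2.97 and 8.42.

    partner + free catalyst → catalyst intermediate A (k = 40.0 M⁻¹ h⁻¹)
    substrate + catalyst intermediate A → catalyst intermediate B (k = 82.0 M⁻¹ h⁻¹)
    catalyst intermediate B ⇌ catalyst intermediate C (K = 1.00, k = 4.40 h⁻¹)
    catalyst intermediate C → free catalyst + product (k = 2.80 h⁻¹)
    partner → decomposed reagent (k = 0.0380 h⁻¹)
    free catalyst + added ligand ⇌ idle complex (K = 420 M⁻¹, k = 36.0 M⁻¹ h⁻¹)

In the flask at 5.00 h, the idle complex, an off-cycle reservoir, held 31.6 % of the catalyst, while catalyst intermediates B and C together held 29.2 %. I used w once more: the 33.0 % read at 60.0 min in the south-east run is more than the 24.1 % that catalyst intermediates B and C held in the same flask at 0.500 h and less than the 37.3 % they held at 2.50 h.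

The readings are simulated for substances that don't exist.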